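The readings stem from a simulated flask for an exercise.

Late in the alpha run homo product has outgrown target, 57.2% against 0% at 120 min, so we ask what the four new flasks do to the late ratio of the two.

| flask | substrate | fresh partner | coupling partner | capture agent | temperature | remark | time |
|---|---|---|---|---|---|---|---|
| theta | 0.29 M | 0.319 M | 0.58 M | 0.029 M | −25 °C | run made earlier |  |
| alpha | 0.29 M | 0.319 M | 0.81 M | 0.029 M | −14 °C | run made earlier |  |
| beta | 0.29 M | 0.319 M | 1.3 M | 0.029 M | −25 °C | run made earlier |  |
| delta | 0.29 M | 0.319 M | 0.58 M | 0.015 M | −14 °C | run made earlier |  |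
| dusk | 0.29 M | 0.319 M | 0.580 M | 0.0290 M | −20 °C | everything together at the start | 1.5 h |
| midnight | 0.29 M | 0.319 M (in portions, 3, over 80 min) | 0.580 M | 0.0290 M | −20 °C | first portion at the start, last at 80 min | 1.5 h |
| dawn | 0.29 M (fed, over 80 min) | 0.319 M | 0.580 M | 0.0290 M | −20 °C | all else is in the flask from the start; the feed brings no volume worth counting | 1.5 h |
| spring | 0.29 M | 0.319 M (fed, over 80 min) | 0.580 M | 0.0290 M |  | the addition at −40 °C, then warmed to −20 °C; the feed brings no volume worth counting | 1.5 h |

| run | time / min | target / % | homo product / % | substrate / % |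
|---|---|---|---|---|
| theta | 8.00 | 0 | 0 | 93.4 |
| theta | 25.0 | 0.9 | 0.9 | 83.6 |
| theta | 40.0 | 0.2 | 0 | 78.2 |
| theta | 60.0 | 1.8 | 2.2 | 69.2 |
| theta | 90.0 | 3.0 | 5.6 | 62.0 |
| alpha | 8.00 | 2.1 | 0 | 75.1 |
| alpha | 15.0 | 0.1 | 2.3 | 62.6 |
| alpha | 30.0 | 1.5 | 9.4 | 40.9 |
| alpha | 60.0 | 2.6 | 29.8 | 20.2 |
| alpha | 120 | 0 | 57.2 | 7.6 |
| beta | 8.00 | 1.1 | 0.5 | 83.4 |
| beta | 15.0 | 0.4 | 0 | 70.7 |
| beta | 30.0 | 3.1 | 0.5 | 50.7 |
| beta | 60.0 | 5.3 | 10.4 | 28.9 |
| beta | 120 | 4.7 | 31.1 | 7.4 |
| delta | 20.0 | 0 | 2.5 | 70.3 |
| delta | 40.0 | 2.3 | 6.7 | 56.1 |
| delta | 60.0 | 1.9 | 15.0 | 47.8 |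
| delta | 80.0 | 2.9 | 22.9 | 39.7 |
| delta | 120 | 0 | 34.9 | 34.1 |

(standard deviation of a reading: 1 percentage point)

- a species is counted by the substrate in it: one homo product counts as two
- the earlier runs were read with a standard deviation of 1 percentage point
- candidate steps: substrate + coupling partner -> open intermediate; coupling partner + fresh partner -> second intermediate; open intermediate + second intermediate <-> target; 2 open intermediate -> homo product; second intermediate -> side product; second intermediate + capture agent -> trapped intermediate

- the flask that comes out highest in share of target in target plus homo product, or "all alike" when all lie within 1.5 percentage points (dusk / midnight / dawn / spring / all alike)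
- share of target in target plus homo product at the end, dusk
- share of target in target plus homo product at the end, midnight
- share of target in target plus homo product at the end, dawn
- share of target in target plus homo product at the end, spring

1. Let o be the odds, target over homo product, read at a late time; it is a ratio of amounts at that moment, not a constant of the steps. Shares turn into o, and we work in log10 of o. The rule we hold to is that log10 o moves in a straight line with temperature and that recipes at one temperature share it; this is our assumption.

2. Theta gives o from 3.0% and 5.6%, delta from 2.9% and 22.9%; these two share a coupling partner charge, though delta has less capture agent. Stretching their line from the span −25 °C to −14 °C over the span −40 °C to −20 °C gives G, the decades of odds between a flask at the lower and one at the upper temperature, 1.14.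

3. Turned round, spring could level with dusk if G were near zero. Moving both target readings against us by 1 percentage point still leaves 0.585. We therefore reckon o of 0.278, a share of 21.8%, for dusk, midnight and dawn, and 79.3% for spring.

4. The forecast also names spring, with 17%, 14%, 27% and 35% for dusk, midnight, dawn and spring, and says “Spring stays cold and converts little, so homo product is tiny.” We part from it on dawn and on the size of spring's share.

5. The flasks gave the following.

    substrate + coupling partner → open intermediate (k = 0.0410 M⁻¹ min⁻¹, Ea = 53.0 kJ mol⁻¹)
    coupling partner + fresh partner → second intermediate (k = 0.930 M⁻¹ min⁻¹, Ea = 45.0 kJ mol⁻¹)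
    open intermediate + second intermediate ⇌ target (K = 2.70 M⁻¹, k = 0.0250 M⁻¹ min⁻¹, Ea = 64.0 kJ mol⁻¹, ΔH = 6.00 kJ mol⁻¹)
    2 open intermediate → homo product (k = 0.0290 M⁻¹ min⁻¹, Ea = 47.0 kJ mol⁻¹)
    second intermediate → side product (k = 0.0410 min⁻¹, Ea = 81.0 kJ mol⁻¹)
    second intermediate + capture agent → trapped intermediate (k = 0.0560 M⁻¹ min⁻¹, Ea = 62.0 kJ mol⁻¹)
    (constants at −20 °C)

Dusk gave 14.9%, midnight 12.6%, dawn 14.7% and spring 60.0%. So the odds of spring lead those of dusk by 0.934 decades, and G, at 1.14, is more than that. Dawn, with G zero against dusk, stands 0.00425 decades below dusk. In spring, coupling partner met fresh partner as it was fed in the cold, and second intermediate stood at 0.198 M at 1.50 h, beside 0.768% homo product. In dusk, by then, second intermediate stood at 0.00810 M and side product had reached 0.296 M, against 0.105 M in spring.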